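Which species leads after 50 min in three flasks that differ in their catalyst loading?

| flask | substrate | capture agent | free catalyst | remark | time |
|---|---|---|---|---|---|
| elm | 0.034 M | 5 mM | 2.7 mol% | run made earlier |  |
| cedar | 0.050 M | 10 mM | 2.7 mol% | run made earlier |  |
| Monday's | 0.050 M | 5.00 mM | 4.6 mol% |  | 50 min |
| Wednesday's | 0.050 M | 5.00 mM | 3.5 mol% |  | 50 min |
| Thursday's | 0.050 M | 5.00 mM | 2.7 mol% |  | 50 min |

1. which of these there is most of at the end, counted by the substrate in it, Monday's (trapped intermediate / side product / target / substrate)
2. which of these there is most of at the end, counted by the substrate in it, Wednesday's (trapped intermediate / side product / target / substrate)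
3. which of these there is most of at the end, counted by the substrate in it, Thursday's (trapped intermediate / side product / target / substrate)
4. how much there is at the end of the one of these that leads, in percent of the substrate charged: Monday's
5. how much there is at the end of the one of these that leads, in percent of the substrate charged: Wednesday's
6. how much there is at the end of the one of these that leads, in percent of the substrate charged: Thursday's

| run | time / min | side product / % | target / % | trapped intermediate / % | substrate / % |
|---|---|---|---|---|---|
| elm | 1.33 | 1.6 | 17.6 | 0.1 | 80.3 |
| elm | 2.50 | 2.5 | 27.0 | 0.5 | 68.1 |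
| elm | 5.00 | 7.3 | 39.5 | 1.3 | 51.0 |
| elm | 10.0 | 15.9 | 47.0 | 2.7 | 33.6 |
| elm | 20.0 | 28.9 | 45.8 | 2.6 | 21.3 |
| cedar | 1.50 | 1.5 | 18.6 | 1.0 | 76.9 |
| cedar | 4.00 | 7.2 | 32.6 | 1.4 | 57.0 |
| cedar | 8.00 | 17.6 | 35.5 | 2.6 | 44.0 |
| cedar | 12.0 | 26.3 | 33.7 | 2.3 | 38.3 |
| cedar | 20.0 | 37.6 | 28.0 | 2.3 | 30.6 |

(each reading ± 0.5 percentage points)

- a species is counted by the substrate in it: one side product counts as two

A side product counts as two, so it is read here as one substrate joined to one target. On that reading, substrate consumes target while both stand in the flask.

The cedar run shows this step at the same 0.050 M of substrate as the new flasks. Its trapped intermediate reads 2.3% and 2.3% against a loading of 2.7 mol%.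

Between those readings, half the side-product gain per minute, divided by mean target times mean substrate (both as fractions of the charge), gives 0.0665 min⁻¹. This is the pair constant κ: the fraction of target lost per minute with [substrate] at its full charge. Multiplied by the fraction of substrate left, it is a pseudo-first-order constant for target. The reading carries the scatter.

At full charge, target's half-life is 10.4 min, shorter than the 50 min run. So my reckoning is that substrate still standing once the catalyst is trapped costs target, and each target lost adds two to the side-product count.

The forecast put target first on Monday's at 63% and Wednesday's at 54%, and side product first on Thursday's at 51%. Of the side step it said: “It runs uncatalysed, even after the catalyst is gone”.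

The flasks give target 53.3% on Monday's, side product 49.0% on Wednesday's and side product 55.6% on Thursday's. Wednesday's target ends at 43.3%. At 25.0 min, Wednesday's flask had 98.2% of its catalyst trapped, with target at 48.4% and side product at 38.3%. Over the second half of Wednesday's flask, κ with the mean amounts gives a side-product gain of 10.7%; the flask added 11 percentage points.

    substrate + free catalyst → catalyst intermediate A (k = 7.70 L mol⁻¹ s⁻¹)
    catalyst intermediate A ⇌ catalyst intermediate B (K = 2.30, k = 0.190 s⁻¹)
    catalyst intermediate B ⇌ free catalyst + target (K = 0.0180 M, k = 1.50 s⁻¹)
    capture agent + catalyst intermediate B → trapped intermediate (k = 1.90 L mol⁻¹ s⁻¹)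
    substrate + target → side product (k = 0.0240 L mol⁻¹ s⁻¹)

In a flask like Wednesday's with 0.0020 M of capture agent, the 0.245% of substrate at the end gives target a half-life of 4254 min by κ. That flask ends with target at 65.3% and side product at 31.1%.

The data are simulated on assumed constants; scatter was added.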